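Start with the easy part: the flasks differ in their equivalents of reagent and in nothing else.

| setting | north-east | south | north-west |
|---|---|---|---|
| substrate | 0.10 M | 0.10 M | 0.10 M |
| reagent | 0.950 equiv | 1.90 equiv | 3.80 equiv |
| free catalyst | 0.1 mol% | 0.1 mol% | 0.1 mol% |
| time | 1.5 h | 1.5 h | 1.5 h |

    reagent + free catalyst ⇌ catalyst intermediate A (K1 = 740 /M, k1 = 4.1 /M/s)
    substrate + catalyst intermediate A → catalyst intermediate B (k2 = 190 /M/s)
    catalyst intermediate B → by-product + catalyst intermediate C (k3 = 0.11 /s)
    catalyst intermediate C → free catalyst + product (k4 = 0.49 /s)
    reagent + by-product ⇌ idle adduct, settled at all times (K5 = 2800 /M)

1. part of the substrate that has reacted at the end, north-east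
2. part of the substrate that has reacted at the end, south
3. part of the substrate that has reacted at the end, north-west
4. what raising the equivalents of reagent from its lowest to its highest value here does to the part of the substrate that has reacted (changes below 5 percentage points count as none) (no change / it falls / it rises)

- for by-product the idle adduct is counted in
- run time (north-east): 1.5 h

Each turn of a catalyst molecule makes one product, so the part of the substrate reacted is the loading times the time, divided by the cycle time, the mean duration of one turn. Release of by-product takes 9.09 s and, while [reagent] stands at its charge, is the rate-limiting step; release of product takes 2.04 s. Together they make the fixed cycle time, the part of a turn that the reagent does not touch: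

fixed cycle time = 11.1 s, which with no other wait gives 48.5% in 1.5 h

Binding substrate takes 0.0526 s at the start, far less than that, and the way back from catalyst intermediate A, at 0.00554 /s, is slower than the way on, at 19.0 /s. I drop both. The wait that remains is free catalyst meeting reagent, one over k times [reagent]. For north-east, with [reagent] at its charge of 0.0950 M:

cycle time = 11.1 s + 2.57 s = 13.7 s, giving 39.4%

But [reagent] falls. Each turn takes one reagent in the first step, and the by-product binds a second, because K times [reagent] for the idle adduct starts in north-east at 270, which at that point leaves nearly all of it bound. Replacing the falling curve by its mean, half the drop below the charge: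

mean [reagent] = 0.0556 M, giving 34.8%

The weak link is that the wait goes with one over [reagent], and the mean of a reciprocal exceeds the reciprocal of the mean. Taking the fall as straight, down to 0.0254 M, the mean wait is a logarithmic mean:

wait = 4.62 s, cycle time = 15.8 s, north-east 34.3%

In south and north-west each turn takes a smaller share of the charge than in north-east, so the plain mean serves:

south: cycle time 12.8 s, 42.2%

north-west: cycle time 11.9 s, 45.5%

Across the flasks the part reacted: it rises, by more than the margin of 5 percentage points.

The forecast gave 34.5%, 42% and 45.4%, with it rises for the trend, holding that “free reagent falls about twice as fast as substrate is used”.

The simulation gives 34.4%, 41.9% and 45.3%; for the trend, it rises, by 11 points. In north-east, 28% of the reagent is left at the end against 66% of the substrate. Taking the fixed cycle time from the cycle time that north-east's result implies leaves a mean wait of 4.58 s. Now take the neighbour of north-east charged with 0.570 equiv of reagent, which keeps 13% of it at 1.50 h. Its logarithmic mean wait added to the fixed cycle time gives 21.1 s, hence 25.6%. That flask reads 25.3%.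

The constants belong to no real substance; the result is computed.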